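The C40 chain is cut at the C10'–C11' single bond inside the C9'=C10'–C11'=C12' diene. The key step is a one-pot Negishi sequence: Cp2ZrCl2-catalysed syn-methylalumination of a terminal alkyne, then Pd2(dba)3/ZnCl2-catalysed alkenyl–alkenyl coupling with a C26 polyenynyl iodide. One operation installs the C9' methyl group, the 9'E geometry and the C10'–C11' bond. The precursor is a C13 ring B alkyne that lacks this methyl group. The step exploits the saturated C7'–C8' tether, which isolates the C9'(CH3)=C10'H unit from ring B and makes it the product of a simple alkyne methylmetalation. Both rings derive from one enol triflate of (4R,6R)-actinol.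

Key step: step 9

Remark: carotenoid numbering is used for locants; ring A is the ring on the acetylenic (C7≡C8) half, ring B the ring on the 7',8'-dihydro half (primed atoms).
Assumption: compounds 1, 5, 8 (all-E isomer) and 11 are taken as purchasable.

Step 1
Reactants: 1 (4R,6R)-4-hydroxy-2,2,6-trimethylcyclohexan-1-one (actinol)
Product: 2 (4R,6R)-4-[(tert-butyldimethylsilyl)oxy]-2,2,6-trimethylcyclohexan-1-one
Conditions: TBSCl, imidazole, DMF, rt
Reagents that add atoms: tert-butyldimethylsilyl chloride, CC(C)(C)[Si](C)(C)Cl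
Why: Silyl ether protection of the unhindered secondary alcohol should proceed cleanly and leaves the carbinol stereocentre, which becomes C3 and C3' of the target, untouched.

Step 2
Reactants: 2 (4R,6R)-4-[(tert-butyldimethylsilyl)oxy]-2,2,6-trimethylcyclohexan-1-one
Product: 4 (R)-4-[(tert-butyldimethylsilyl)oxy]-2,6,6-trimethylcyclohex-1-en-1-yl trifluoromethanesulfonate, via lithium enolate 3 (not isolated)
Conditions: LDA, THF, −78 to 0 °C; then PhNTf2, −78 °C to rt
Reagents that add atoms: N-phenylbis(trifluoromethanesulfonimide), O=S(=O)(N(c1ccccc1)S(=O)(=O)C(F)(F)F)C(F)(F)F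
Why: Enol triflate formation: the gem-dimethyl carbon is quaternary, so the ketone can enolise only towards the methyl-bearing carbon and a single tetrasubstituted enolate is O-sulfonylated; the methyl-bearing stereocentre is erased on purpose and the silyloxy stereocentre is remote.

Step 3
Reactants: 4 (R)-4-[(tert-butyldimethylsilyl)oxy]-2,6,6-trimethylcyclohex-1-en-1-yl trifluoromethanesulfonate; 5 (E)-3-methylpent-2-en-4-yn-1-ol
Product: 6 (E)-5-[(R)-4-[(tert-butyldimethylsilyl)oxy]-2,6,6-trimethylcyclohex-1-en-1-yl]-3-methylpent-2-en-4-yn-1-ol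
Conditions: Pd(PPh3)4 (5 mol%), CuI (10 mol%), i-Pr2NH, DMF, 40 °C, degassed
Reagents that add atoms: none
Why: Sonogashira coupling of the alkenyl triflate with the terminal alkyne should form the C6–C7 bond with the ring A double bond fixed at C5=C6 by the triflate, the 9E geometry of 5 retained and the free allylic alcohol tolerated; no stereocentre is formed.

Step 4
Reactants: 6 (E)-5-[(R)-4-[(tert-butyldimethylsilyl)oxy]-2,6,6-trimethylcyclohex-1-en-1-yl]-3-methylpent-2-en-4-yn-1-ol
Product: 7 [(E)-5-((R)-4-hydroxy-2,6,6-trimethylcyclohex-1-en-1-yl)-3-methylpent-2-en-4-yn-1-yl]triphenylphosphonium bromide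
Conditions: PPh3·HBr (1.5 equiv), MeOH, rt then 40 °C
Reagents that add atoms: triphenylphosphine hydrobromide, [Br-].c1ccc(cc1)[PH+](c1ccccc1)c1ccccc1
Why: Phosphonium salt formation from an allylic alcohol: acid activation lets PPh3 substitute at the primary allylic terminus, and the acidic methanol should also cleave the silyl ether, which is not needed further; the carbinol stereocentre is not involved.

Step 5
Reactants: 7 [(E)-5-((R)-4-hydroxy-2,6,6-trimethylcyclohex-1-en-1-yl)-3-methylpent-2-en-4-yn-1-yl]triphenylphosphonium bromide; 8 (2E,4E,6E)-2,7-dimethylocta-2,4,6-trienedial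
Product: 9 (2E,4E,6E,8E,10E)-13-[(R)-4-hydroxy-2,6,6-trimethylcyclohex-1-en-1-yl]-2,7,11-trimethyltrideca-2,4,6,8,10-pentaen-12-ynal
Conditions: 8 (2 equiv), NaOMe, MeOH/CH2Cl2, 0 °C to rt; then EtOAc/heptane, 70 °C, dark (E/Z equilibration), crystallisation
Reagents that add atoms: none
Why: Wittig olefination of one aldehyde group of the symmetrical dialdehyde (used in excess, and more electrophilic than the longer product aldehyde) should form C11=C12, the hindered 11Z isomer being converted thermally into the all-E aldehyde; the free hydroxyl is tolerated and no stereocentre is formed.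

Step 6
Reactants: 9 (2E,4E,6E,8E,10E)-13-[(R)-4-hydroxy-2,6,6-trimethylcyclohex-1-en-1-yl]-2,7,11-trimethyltrideca-2,4,6,8,10-pentaen-12-ynal
Product: 10 (R)-4-[(3E,5E,7E,9E,11E,13E)-14-iodo-3,7,12-trimethyltetradeca-3,5,7,9,11,13-hexaen-1-yn-1-yl]-3,5,5-trimethylcyclohex-3-en-1-ol
Conditions: CrCl2 (8 equiv), CHI3 (2.5 equiv), THF/1,4-dioxane, 0 °C to rt, dark
Reagents that add atoms: iodoform, IC(I)I
Why: Takai olefination: the geminal dichromium species formed from CHI3 and divalent chromium adds to the aldehyde and eliminates to the (E)-alkenyl iodide, adding C11' with the required 11'E geometry while the hydroxyl, the alkyne and the polyene are tolerated; no stereocentre is formed.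

Step 7
Reactants: 4 (R)-4-[(tert-butyldimethylsilyl)oxy]-2,6,6-trimethylcyclohex-1-en-1-yl trifluoromethanesulfonate; 11 (4-bromobut-1-yn-1-yl)trimethylsilane
Product: 13 tert-butyldimethyl({(R)-3,5,5-trimethyl-4-[4-(trimethylsilyl)but-3-yn-1-yl]cyclohex-3-en-1-yl}oxy)silane, via organozinc bromide 12 (not isolated)
Conditions: 11, Zn dust (activated), LiCl, THF, 50 °C; then 4, PdCl2(dppf) (5 mol%), THF/NMP, 60 °C
Reagents that add atoms: none
Why: Negishi C(sp2)–C(sp3) coupling: the wide-bite-angle dppf ligand should favour reductive elimination over β-hydride elimination, the ring B double bond is fixed at C5'=C6' by the triflate (no dehydration regiochemistry to control), and the C-silyl group masks the acidic alkyne C–H; no stereocentre is formed.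

Step 8
Reactants: 13 tert-butyldimethyl({(R)-3,5,5-trimethyl-4-[4-(trimethylsilyl)but-3-yn-1-yl]cyclohex-3-en-1-yl}oxy)silane
Product: 14 (R)-4-(but-3-yn-1-yl)-3,5,5-trimethylcyclohex-3-en-1-ol
Conditions: TBAF (2.5 equiv), THF, rt
Reagents that add atoms: none
Why: Fluoride-mediated desilylation should cleave both the alkynyl C–Si bond and the O–Si bond in one operation without touching the stereocentre or the tetrasubstituted alkene.

Step 9
Reactants: 14 (R)-4-(but-3-yn-1-yl)-3,5,5-trimethylcyclohex-3-en-1-ol; 10 (R)-4-[(3E,5E,7E,9E,11E,13E)-14-iodo-3,7,12-trimethyltetradeca-3,5,7,9,11,13-hexaen-1-yn-1-yl]-3,5,5-trimethylcyclohex-3-en-1-ol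
Product: 17 (all-E)-(3R,3'R)-7,8-didehydro-7',8'-dihydro-β,β-carotene-3,3'-diol, via alkenylalane 15 (not isolated), via iodide aluminium alkoxide 16 (not isolated)
Conditions: 14, Me3Al (3.5 equiv), Cp2ZrCl2 (25 mol%), CH2Cl2, 0 °C to rt; volatiles removed in vacuo, THF; then 10 premixed with Me3Al (1.05 equiv, THF, 0 °C), ZnCl2 (30 mol%), Pd2(dba)3 (2.5 mol%), tri(2-furyl)phosphine (10 mol%), rt, dark; aq. Rochelle salt
Reagents that add atoms: trimethylaluminium, C[Al](C)C
Why: Cp2ZrCl2 and Me3Al form a methylzirconium–aluminate species that adds CH3 and metal syn across the terminal alkyne of 14 (CH3 to C9', metal to C10'), giving the (E)-alkenylalane 15; ZnCl2 relays the alkenyl group to palladium after zerovalent palladium has inserted into the C11'–I bond of 16 with retention, and reductive elimination forms the C10'–C11' bond. The closest known reaction type is the tandem Cp2ZrCl2-catalysed carboalumination/Negishi alkenyl–alkenyl coupling established for methyl-branched polyenes. No ring is closed and no stereocentre is created; the 9'E geometry follows from syn-carbometalation and the 11'E geometry from stereoretentive coupling of the E-iodide. The step needs regioselective methylalumination and chemoselectivity over the C7≡C8 triple bond and the polyene: the alkyne of 14 is terminal, unhindered and, because C7'–C8' is saturated, not conjugated to ring B, whereas C7≡C8 is internal and flanked by the fully substituted C6 and C9, and volatile Me3Al is stripped before 16 is added. Both hydroxyl groups are masked in the flask as dimethylaluminium alkoxides and should be released on aqueous work-up, so no protecting-group step follows.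

Compound list
1 | (4R,6R)-4-hydroxy-2,2,6-trimethylcyclohexan-1-one (actinol) | O=C1C(C)(C)C[C@H](O)C[C@H]1C | starting material
2 | (4R,6R)-4-[(tert-butyldimethylsilyl)oxy]-2,2,6-trimethylcyclohexan-1-one | O=C1C(C)(C)C[C@H](O[Si](C)(C)C(C)(C)C)C[C@H]1C | intermediate
3 | lithium (R)-4-[(tert-butyldimethylsilyl)oxy]-2,6,6-trimethylcyclohex-1-en-1-olate (not isolated) | CC1=C([O-])C(C)(C)C[C@H](O[Si](C)(C)C(C)(C)C)C1.[Li+] | intermediate
4 | (R)-4-[(tert-butyldimethylsilyl)oxy]-2,6,6-trimethylcyclohex-1-en-1-yl trifluoromethanesulfonate | CC1=C(OS(=O)(=O)C(F)(F)F)C(C)(C)C[C@H](O[Si](C)(C)C(C)(C)C)C1 | intermediate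
5 | (E)-3-methylpent-2-en-4-yn-1-ol | C#C/C(C)=C/CO | starting material
6 | (E)-5-[(R)-4-[(tert-butyldimethylsilyl)oxy]-2,6,6-trimethylcyclohex-1-en-1-yl]-3-methylpent-2-en-4-yn-1-ol | CC1=C(C#C/C(C)=C/CO)C(C)(C)C[C@H](O[Si](C)(C)C(C)(C)C)C1 | intermediate
7 | [(E)-5-((R)-4-hydroxy-2,6,6-trimethylcyclohex-1-en-1-yl)-3-methylpent-2-en-4-yn-1-yl]triphenylphosphonium bromide | CC1=C(C#C/C(C)=C/C[P+](c2ccccc2)(c2ccccc2)c2ccccc2)C(C)(C)C[C@H](O)C1.[Br-] | intermediate
8 | (2E,4E,6E)-2,7-dimethylocta-2,4,6-trienedial | O=C/C(C)=C/C=C/C=C(C)/C=O | starting material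
9 | (2E,4E,6E,8E,10E)-13-[(R)-4-hydroxy-2,6,6-trimethylcyclohex-1-en-1-yl]-2,7,11-trimethyltrideca-2,4,6,8,10-pentaen-12-ynal | CC1=C(C#C/C(C)=C/C=C/C(C)=C/C=C/C=C(C)/C=O)C(C)(C)C[C@H](O)C1 | intermediate
10 | (R)-4-[(3E,5E,7E,9E,11E,13E)-14-iodo-3,7,12-trimethyltetradeca-3,5,7,9,11,13-hexaen-1-yn-1-yl]-3,5,5-trimethylcyclohex-3-en-1-ol | CC1=C(C#C/C(C)=C/C=C/C(C)=C/C=C/C=C(C)/C=C/I)C(C)(C)C[C@H](O)C1 | intermediate
11 | (4-bromobut-1-yn-1-yl)trimethylsilane | C[Si](C)(C)C#CCCBr | starting material
12 | [4-(trimethylsilyl)but-3-yn-1-yl]zinc bromide (not isolated) | C[Si](C)(C)C#CCC[Zn]Br | intermediate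
13 | tert-butyldimethyl({(R)-3,5,5-trimethyl-4-[4-(trimethylsilyl)but-3-yn-1-yl]cyclohex-3-en-1-yl}oxy)silane | CC1=C(CCC#C[Si](C)(C)C)C(C)(C)C[C@H](O[Si](C)(C)C(C)(C)C)C1 | intermediate
14 | (R)-4-(but-3-yn-1-yl)-3,5,5-trimethylcyclohex-3-en-1-ol | CC1=C(CCC#C)C(C)(C)C[C@H](O)C1 | intermediate
15 | dimethylaluminium (R)-4-[(E)-4-(dimethylalumanyl)-3-methylbut-3-en-1-yl]-3,5,5-trimethylcyclohex-3-en-1-olate (not isolated) | CC1=C(CC/C(C)=C/[Al](C)C)C(C)(C)C[C@H](O[Al](C)C)C1 | intermediate
16 | dimethylaluminium alkoxide of iodide 10 (not isolated) | CC1=C(C#C/C(C)=C/C=C/C(C)=C/C=C/C=C(C)/C=C/I)C(C)(C)C[C@H](O[Al](C)C)C1 | intermediate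
17 | (all-E)-(3R,3'R)-7,8-didehydro-7',8'-dihydro-β,β-carotene-3,3'-diol | CC1=C(C#C/C(C)=C/C=C/C(C)=C/C=C/C=C(C)/C=C/C=C(\C)CCC2=C(C)C[C@@H](O)CC2(C)C)C(C)(C)C[C@H](O)C1 | target

Total step count: 9 steps.
Longest linear sequence: 7 steps (steps 1, 2, 3, 4, 5, 6 and 9); steps 7 and 8 form the short branch from triflate 4.

Steps most likely to fail

Step 9 (key step). Protonolysis of the alkenylalane or transfer of a methyl group in place of the alkenyl group may compete with the coupling, and the Lewis-acidic medium may scramble the E/Z geometry of the polyenyl iodide. The fallback separates carbometalation from coupling and reverses the polarity. It sets out from 14 and from 9 and comes back at 17. From 14, the same Cp2ZrCl2/Me3Al methylalumination is quenched with I2 to give the alkenyl iodide (R)-4-[(E)-4-iodo-3-methylbut-3-en-1-yl]-3,5,5-trimethylcyclohex-3-en-1-ol F1. From 9, Takai–Utimoto olefination (Cl2CHBpin, CrCl2, LiI, THF) should give the C26 (E)-alkenyl pinacol boronate F2. Suzuki–Miyaura coupling of F1 with F2 (Pd(OAc)2, SPhos, K3PO4, THF/H2O, rt, dark) tolerates both free hydroxyl groups, forms the same C10'–C11' bond and gives 17.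

Step 7. Oxidative addition into the C–OTf bond, which is flanked by a methyl-bearing and a gem-dimethyl carbon, may be slow, so that β-hydride elimination, reduction of the triflate or decay of the zinc reagent takes over. The fallback builds the side chain at the ketone oxidation level; it sets out from 4 and comes back at 14, replacing steps 7 and 8. Stille coupling of 4 with (E)-4-(tributylstannyl)but-3-en-2-one (Pd2(dba)3, AsPh3, NMP, 60 °C) should give (E)-4-[(R)-4-[(tert-butyldimethylsilyl)oxy]-2,6,6-trimethylcyclohex-1-en-1-yl]but-3-en-2-one F3. Conjugate reduction of the enone with [(Ph3P)CuH]6 (benzene, rt) gives the saturated ketone 4-[(R)-4-[(tert-butyldimethylsilyl)oxy]-2,6,6-trimethylcyclohex-1-en-1-yl]butan-2-one F4. Kinetic deprotonation at the methyl group (LDA, THF, −78 °C) and trapping with ClP(O)(OEt)2 gives the enol phosphate F5, which with further LDA (2.2 equiv, −78 °C to rt) eliminates to the terminal alkyne tert-butyl{[(R)-4-(but-3-yn-1-yl)-3,5,5-trimethylcyclohex-3-en-1-yl]oxy}dimethylsilane F6. TBAF (THF, rt) then gives 14.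

Step 6. The extended polyenal may be attacked sluggishly by the dichromium reagent, the new double bond may form with incomplete E selectivity, and the product may degrade under excess divalent chromium or light. The fallback reaches the iodide through an alkyne; it sets out from 9 and comes back at 10. Colvin homologation (TMSCHN2, LDA, THF, −78 °C to rt) should convert the aldehyde into the terminal enyne (R)-4-[(3E,5E,7E,9E,11E)-3,7,12-trimethyltetradeca-3,5,7,9,11-pentaen-1,13-diyn-1-yl]-3,5,5-trimethylcyclohex-3-en-1-ol F7. Hydrostannation (Bu3SnH, PdCl2(PPh3)2, THF, 0 °C) should place tin at the terminal carbon, because the alkyne sits on the methyl-branched C13', giving the (E)-alkenylstannane F8. Iododestannylation (I2, CH2Cl2, 0 °C, dark) then gives 10.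

Further compounds
F1 | step 9 | (R)-4-[(E)-4-iodo-3-methylbut-3-en-1-yl]-3,5,5-trimethylcyclohex-3-en-1-ol | CC1=C(CC/C(C)=C/I)C(C)(C)C[C@H](O)C1
F2 | step 9 | (R)-3,5,5-trimethyl-4-[(3E,5E,7E,9E,11E,13E)-3,7,12-trimethyl-14-(4,4,5,5-tetramethyl-1,3,2-dioxaborolan-2-yl)tetradeca-3,5,7,9,11,13-hexaen-1-yn-1-yl]cyclohex-3-en-1-ol | CC1=C(C#C/C(C)=C/C=C/C(C)=C/C=C/C=C(C)/C=C/B2OC(C)(C)C(C)(C)O2)C(C)(C)C[C@H](O)C1
F3 | step 7 | (E)-4-[(R)-4-[(tert-butyldimethylsilyl)oxy]-2,6,6-trimethylcyclohex-1-en-1-yl]but-3-en-2-one | CC1=C(/C=C/C(C)=O)C(C)(C)C[C@H](O[Si](C)(C)C(C)(C)C)C1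
F4 | step 7 | 4-[(R)-4-[(tert-butyldimethylsilyl)oxy]-2,6,6-trimethylcyclohex-1-en-1-yl]butan-2-one | CC1=C(CCC(C)=O)C(C)(C)C[C@H](O[Si](C)(C)C(C)(C)C)C1
F5 | step 7 | 4-[(R)-4-[(tert-butyldimethylsilyl)oxy]-2,6,6-trimethylcyclohex-1-en-1-yl]but-1-en-2-yl diethyl phosphate | CC1=C(CCC(=C)OP(=O)(OCC)OCC)C(C)(C)C[C@H](O[Si](C)(C)C(C)(C)C)C1
F6 | step 7 | tert-butyl{[(R)-4-(but-3-yn-1-yl)-3,5,5-trimethylcyclohex-3-en-1-yl]oxy}dimethylsilane | CC1=C(CCC#C)C(C)(C)C[C@H](O[Si](C)(C)C(C)(C)C)C1
F7 | step 6 | (R)-4-[(3E,5E,7E,9E,11E)-3,7,12-trimethyltetradeca-3,5,7,9,11-pentaen-1,13-diyn-1-yl]-3,5,5-trimethylcyclohex-3-en-1-ol | CC1=C(C#C/C(C)=C/C=C/C(C)=C/C=C/C=C(C)/C#C)C(C)(C)C[C@H](O)C1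
F8 | step 6 | (R)-3,5,5-trimethyl-4-[(3E,5E,7E,9E,11E,13E)-3,7,12-trimethyl-14-(tributylstannyl)tetradeca-3,5,7,9,11,13-hexaen-1-yn-1-yl]cyclohex-3-en-1-ol | CC1=C(C#C/C(C)=C/C=C/C(C)=C/C=C/C=C(C)/C=C/[Sn](CCCC)(CCCC)CCCC)C(C)(C)C[C@H](O)C1
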